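The data are simulated for an exercise, and the scatter is random.

The ratio I watch as G turns into J over the catalyst E is one of two logarithmic drops, the drop being the logarithm of charge over reading of G at one clock time: at 0.98 h it stands at 2.18 in the epsilon run and 0.275 in the zeta run, and the first over the second, 7.93, is the drop ratio.

| flask | G | E | time |
|---|---|---|---|
| zeta | 0.200 M | 0.00100 M |  |
| epsilon | 0.200 M | 0.00300 M |  |
| alpha | 0.0500 M | 0.00100 M | 5.7 h |

| run | time / h | [G] / M |
|---|---|---|
| zeta run | 0.32 | 0.1755 |
| zeta run | 0.98 | 0.1519 |
| zeta run | 1.9 | 0.1247 |
| zeta run | 3.0 | 0.0982 |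
| zeta run | 4.3 | 0.0799 |
| zeta run | 5.7 | 0.0658 |
| epsilon run | 0.32 | 0.1086 |
| epsilon run | 0.98 | 0.0226 |
| epsilon run | 1.9 | 0.0020 |
| epsilon run | 3.0 | 3 × 10⁻⁴ |
| epsilon run | 4.3 | 4 × 10⁻⁴ |
| epsilon run | 5.7 | 0.0030 |

(each reading ± 0.002 M)

1. apparent order in [E] of the starting rate, round the charge of the zeta run (the rate where two percent of its G have turned into J)
2. G in the alpha run at 5.7 h, as a share of the G charged

- Overall: G -> J, with E as catalyst.
- Constant volume, constant temperature.
- What is held in complexes is read along with the free species.
- An order is taken over about fifteen percent of the charge, up and down.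

I take that clock time because the epsilon reading there, 0.0226 M, stands clear of the scatter, while its next reading, 0.0020 M, is level with the scatter. If G falls pseudo-first-order, with a rate constant proportional to a power n of the E charged and a catalyst decay following one curve in both runs, integrating gives each drop as that power times one common time integral. The integral cancels in the ratio, so n is ln(drop ratio)/ln(3.00), which I reckon at 1.88. At 0.32 h the ratio reads 4.67, lower than at the later time, so the cancellation is imperfect; but the zeta drop there is about half as large, and I commit to the later pair. The alpha run has the E of the zeta run, so a pseudo-first-order drop there would equal the zeta drop at 5.7 h, leaving 32.9 % of its charge as G.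

The forecast sets the order at 1.3, below mine, on the ground: “Comparing starting rates gives a ratio of about 4–5 for threefold E”; by a separate estimate of a mean rate constant for the alpha run, it sets the share at 24 %, below mine.

The flask gives an order of 2.1 and leaves 27.3 % of the alpha charge as G.

    E + G ⇌ EG, settled at all times (3.810 L mol⁻¹)
    EG + E → J + 2 E (1.436 × 10⁵ L mol⁻¹ h⁻¹)
    G → Qi (0.1112 h⁻¹)
    E → Qa (0.3564 h⁻¹)

At the point named in the question, the epsilon run makes J at 0.31 M h⁻¹ and the zeta run at 0.033 M h⁻¹, a ratio of 9.39, above my drop ratio of 7.93. Taken between the alpha and zeta runs at 5.7 h, with E equal, the same ratio of drops comes to 1.17.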